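**Retrosynthetic overview**
1. Ring C (the butenolide) is made last from CO2: the C16–C13 and C15–O bonds come from zinc-mediated carboxylation of the 2-alkynyl bromide 21, followed, without purification of the intermediate acid, by silver-catalysed closure (step 14).
2. Enabling feature: the C13≡C14 triple bond next to the C15 bromomethylene. After zinc insertion this propargyl/allenyl unit is nucleophilic at C13 towards CO2 and leaves a C13=C14=C15 allene whose terminal C15 accepts the new carboxyl oxygen.
3. Side chain: C12–C13 by acetylide alkylation, C9–C11 by convex-face alkylation of a C8 enolate, C17 by methylenation of the C8 ketone.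
4. Ring B (second ring) by aldol condensation onto ring A; C20 by cis-selective conjugate addition to the resulting octalone.
5. Ring A (first ring, bought as a cyclohexenone): C4 by catalytic asymmetric conjugate addition of Me2Zn, C5 by aldol/dehydration and ester-directed hydrogenation. Ring order: A, B, C.

Key step: step 14

Remark: labdane numbering is used (C1–C10 decalin, C11–C12 side chain, C13–C16 butenolide with C16 the carbonyl, C17 exocyclic methylene, C18 methyl and C19 acetoxymethyl on C4, C20 methyl on C10); the SMILES is read as the cis-fused decalin (4R,5R,9R,10S), in which H-5, C19, C20 and C11 all lie on one face, and this isomer is the one made.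

Step 1
Reactants: 1 ethyl 2-(2-methyl-1,3-dioxolan-2-yl)acetate
Product: 2 2-(2-methyl-1,3-dioxolan-2-yl)acetaldehyde
Conditions: i-Bu2AlH (1.05 equiv), CH2Cl2, −78 °C; MeOH, then H2O
Reagents that add atoms: none
Why: Partial reduction of the ester at low temperature stops at the aluminium hemiacetal and should release the aldehyde on work-up; no stereocentre is involved.

Step 2
Reactants: 3 methyl 3-oxocyclohex-1-ene-1-carboxylate; 2 2-(2-methyl-1,3-dioxolan-2-yl)acetaldehyde
Product: 5 methyl (1R)-2-[1-hydroxy-2-(2-methyl-1,3-dioxolan-2-yl)ethyl]-1-methyl-3-oxocyclohexane-1-carboxylate (diastereomer mixture at C5/C6), via methylzinc enolate 4 (not isolated)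
Conditions: Me2Zn (3 equiv), (CuOTf)2·C6H6 (2.5 mol %), chiral bidentate sulfonate–NHC ligand (from its imidazolinium salt, 5 mol %), Et2O, −30 °C; then 2, −78 → −30 °C; H2O
Reagents that add atoms: dimethylzinc C[Zn]C
Why: Copper-catalysed asymmetric conjugate addition of Me2Zn to the β-(methoxycarbonyl) enone, in which the chiral NHC–copper complex sets the quaternary C4 centre (ligand enantiomer chosen for R), gives the zinc enolate regiospecifically at C5, and its aldol addition to 2 forms the C5–C6 bond (the C5 and C6 configurations are erased in step 3).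

Step 3
Reactants: 5 methyl (1R)-2-[1-hydroxy-2-(2-methyl-1,3-dioxolan-2-yl)ethyl]-1-methyl-3-oxocyclohexane-1-carboxylate
Product: 7 methyl (1R)-1-methyl-2-[2-(2-methyl-1,3-dioxolan-2-yl)ethylidene]-3-oxocyclohexane-1-carboxylate (drawn as the Z isomer), via mesylate 6 (not isolated)
Conditions: MsCl, Et3N, CH2Cl2, 0 °C; then DBU, rt
Reagents that add atoms: none
Why: Mesylation of the β-hydroxy ketone and E1cB elimination complete an aldol condensation to the exocyclic enone, whose alkene geometry is of no consequence for step 4.

Step 4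
Reactants: 7 methyl (1R)-1-methyl-2-[2-(2-methyl-1,3-dioxolan-2-yl)ethylidene]-3-oxocyclohexane-1-carboxylate
Product: 8 methyl (1R,2S)-1-methyl-2-[2-(2-methyl-1,3-dioxolan-2-yl)ethyl]-3-oxocyclohexane-1-carboxylate
Conditions: H2 (1 atm), [Ir(cod)(PCy3)(py)]PF6 (5 mol %), CH2Cl2, rt
Reagents that add atoms: none
Why: Carbonyl-directed homogeneous hydrogenation, in which the cationic iridium centre chelated by the C19 ester carbonyl and the adjacent C5=C6 bond should deliver H2 to the alkene face syn to the ester, so that H-5 ends up cis to C19.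

Step 5
Reactants: 8 methyl (1R,2S)-1-methyl-2-[2-(2-methyl-1,3-dioxolan-2-yl)ethyl]-3-oxocyclohexane-1-carboxylate
Product: 10 methyl (1R,8aR)-1-methyl-6-oxo-1,2,3,4,6,7,8,8a-octahydronaphthalene-1-carboxylate, via diketone 9 (not isolated)
Conditions: 1 M HCl, THF, rt; neutralise, concentrate; then NaOMe (0.3 equiv), MeOH, 0 °C → rt
Reagents that add atoms: water O
Why: Acidic ketal hydrolysis followed by base-mediated intramolecular aldol condensation (the ring-closing half of a Robinson annulation) closes ring B, and C5 should keep its configuration because enolisation of the ring ketone and γ-deprotonation of the product occur towards C1 and not at the neopentyl C5–H.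

Step 6
Reactants: 10 methyl (1R,8aR)-1-methyl-6-oxo-1,2,3,4,6,7,8,8a-octahydronaphthalene-1-carboxylate
Product: 11 methyl (1R,4aR,8aR)-1,4a-dimethyl-6-[(trimethylsilyl)oxy]-1,2,3,4,4a,7,8,8a-octahydronaphthalene-1-carboxylate
Conditions: MeMgBr, CuBr·SMe2 (10 mol %), Me3SiCl, HMPA, THF, −78 °C; Et3N
Reagents that add atoms: methylmagnesium bromide C[Mg]Br; chlorotrimethylsilane C[Si](C)(C)Cl
Why: Copper-catalysed conjugate addition with in situ silylation, in which methyl should add to C10 from the face of H-5 and opposite the axial C18 methyl on C4 (the usual cis-selective addition to an octalone with a ring-fusion hydrogen), giving the cis-fused decalin with a regiodefined C8=C9 silyl enol ether.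

Step 7
Reactants: 11 methyl (1R,4aR,8aR)-1,4a-dimethyl-6-[(trimethylsilyl)oxy]-1,2,3,4,4a,7,8,8a-octahydronaphthalene-1-carboxylate; 12 methyl bromoacetate
Product: 13 methyl (1R,4aR,5S,8aR)-5-(2-methoxy-2-oxoethyl)-1,4a-dimethyl-6-oxodecahydronaphthalene-1-carboxylate
Conditions: BnMe3N+ F− (anhydrous), 4 Å MS, THF, 0 °C → rt
Reagents that add atoms: none
Why: Fluoride-promoted regiospecific C-alkylation of the silyl enol ether with the α-bromo ester, in which the electrophile should enter C9 on the convex face of the cis-fused bicycle, away from ring A and its C18 methyl, placing C11 cis to the C10 methyl.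

Step 8
Reactants: 13 methyl (1R,4aR,5S,8aR)-5-(2-methoxy-2-oxoethyl)-1,4a-dimethyl-6-oxodecahydronaphthalene-1-carboxylate
Product: 14 methylene diester (C8=C17 alkene; CO2Me as C19 on C4; CH2CO2Me on C9; 4R,5R,9R,10S)
Conditions: Zn, CH2Br2, TiCl4, THF/CH2Cl2, 0 °C → rt
Reagents that add atoms: dibromomethane BrCBr
Why: Takai–Lombardo methylenation is non-basic and ketone-selective, so both esters and the kinetically set, epimerisable C9 centre should survive.

Step 9
Reactants: 14 methylene diester
Product: 15 diol (19-hydroxy; CH2CH2OH on C9; 4R,5R,9R,10S)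
Conditions: LiAlH4, THF, 0 °C → rt; H2O
Reagents that add atoms: none
Why: Hydride reduction of both methyl esters to primary alcohols, the 1,1-disubstituted alkene being inert.

Step 10
Reactants: 15 diol
Product: 16 iodo alcohol (12-iodo; 19-hydroxy; 4R,5R,9R,10S)
Conditions: I2, PPh3, imidazole, CH2Cl2, 0 °C
Reagents that add atoms: iodine II
Why: Appel-type iodination proceeds by SN2 displacement only at the unhindered C12 carbinol, the neopentyl C19 alcohol being returned on work-up.

Step 11
Reactants: 16 iodo alcohol; 17 tert-butyldimethyl(prop-2-yn-1-yloxy)silane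
Product: 19 alkynyl alcohol (C9–CH2CH2–C≡C–CH2OTBS; 19-hydroxy; 4R,5R,9R,10S), via lithium acetylide 18 (not isolated)
Conditions: 17 (2.5 equiv), n-BuLi (2.4 equiv), THF, −78 °C; then 16, DMPU, −78 °C → rt
Reagents that add atoms: none
Why: SN2 alkylation of the lithium acetylide with the primary iodide in a dipolar cosolvent forms the C12–C13 bond, the excess acetylide also deprotonating the free C19 hydroxyl.

Step 12
Reactants: 19 alkynyl alcohol
Product: 20 acetate (19-acetoxy; C15 OTBS; 4R,5R,9R,10S)
Conditions: Ac2O, pyridine, DMAP (cat.), CH2Cl2, rt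
Reagents that add atoms: acetic anhydride CC(=O)OC(C)=O
Why: DMAP-catalysed acylation of the neopentyl primary alcohol installs the acetate of the target, which then serves as its own protecting group.

Step 13
Reactants: 20 acetate
Product: 21 propargylic bromide (C9–CH2CH2–C≡C–CH2Br; 19-acetoxy; 4R,5R,9R,10S)
Conditions: Ph3PBr2, CH2Cl2, 0 °C → rt
Reagents that add atoms: dibromotriphenylphosphorane BrP(Br)(c1ccccc1)(c1ccccc1)c1ccccc1
Why: Dibromotriphenylphosphorane converts the primary propargylic silyl ether directly into the bromide through an oxyphosphonium intermediate (Appel-type SN2), leaving the acetate and both C–C multiple bonds untouched.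

Step 14
Reactants: 21 propargylic bromide
Product: 25 target compound CNP0350004.1, via propargylzinc bromide 22 (not isolated), via bromozinc allenoate 23 (not isolated), via allenoic acid 24 (not isolated)
Conditions: Zn dust, LiCl, THF, 0 °C; CO2 (1 atm), MgCl2, 0 °C → rt; AcOH; filter, H2O wash, solvent switch to acetone (crude 24 not purified); AgNO3 (10 mol %), rt
Reagents that add atoms: carbon dioxide O=C=O
Why: Proposed new method: zinc inserts into the propargylic C15–Br bond to give the ambident propargyl/allenyl zinc 22, which should add to CO2 through a six-membered SE2' transition state at its γ-carbon C13 (new C16–C13 bond) to give the 2,3-allenoate 23; after protonation to acid 24, AgNO3 activates the distal C14=C15 bond of the allene, the carboxyl oxygen closes ring C by 5-endo-trig attack on the terminal C15 (new C15–O bond), and protodemetalation at C14 gives the conjugated butenolide. The closest known reaction types are the carbonation of 2-alkynyl Grignard reagents to 2-substituted buta-2,3-dienoic acids, the zinc-mediated Barbier addition of 1-bromo-2-alkynes to aldehydes at the γ-carbon, and the silver-catalysed cycloisomerisation of 2,3-allenoic acids to butenolides; telescoping them with CO2 as the only added building block is the new element. No stereocentre is formed. The step needs γ- over α-carboxylation, which the primary C15–Zn terminus and the SE2' pathway should secure (any 3-alkynoic acid from α-attack cannot give the butenolide and would be removed), and 5-endo over 4-exo closure, which the geometry of the 2,3-allenoic acid imposes. The neopentyl acetate and the 1,1-disubstituted C8=C17 alkene are inert to organozinc halides and to AgNO3, and the filtration and water wash before the silver salt is added remove the excess zinc metal and the chloride and bromide salts that would otherwise consume the catalyst.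

**Compound list**
1 | ethyl 2-(2-methyl-1,3-dioxolan-2-yl)acetate | CCOC(=O)CC1(C)OCCO1 | starting material
2 | 2-(2-methyl-1,3-dioxolan-2-yl)acetaldehyde | O=CCC1(C)OCCO1 | intermediate
3 | methyl 3-oxocyclohex-1-ene-1-carboxylate | COC(=O)C1=CC(=O)CCC1 | starting material
4 | methyl (1R)-1-methyl-3-[(methylzincio)oxy]cyclohex-2-ene-1-carboxylate (methylzinc enolate) | C[Zn]OC1=C[C@](C)(C(=O)OC)CCC1 | intermediate
5 | methyl (1R)-2-[1-hydroxy-2-(2-methyl-1,3-dioxolan-2-yl)ethyl]-1-methyl-3-oxocyclohexane-1-carboxylate (diastereomer mixture at C5/C6) | CC1(CC(O)C2[C@](C)(C(=O)OC)CCCC2=O)OCCO1 | intermediate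
6 | methanesulfonate of 5 (mesylate) | CC1(CC(OS(C)(=O)=O)C2[C@](C)(C(=O)OC)CCCC2=O)OCCO1 | intermediate
7 | methyl (1R)-1-methyl-2-[2-(2-methyl-1,3-dioxolan-2-yl)ethylidene]-3-oxocyclohexane-1-carboxylate (Z drawn) | CC1(C/C=C2/[C@](C)(C(=O)OC)CCCC2=O)OCCO1 | intermediate
8 | methyl (1R,2S)-1-methyl-2-[2-(2-methyl-1,3-dioxolan-2-yl)ethyl]-3-oxocyclohexane-1-carboxylate | CC1(CC[C@H]2[C@](C)(C(=O)OC)CCCC2=O)OCCO1 | intermediate
9 | methyl (1R,2S)-1-methyl-3-oxo-2-(3-oxobutyl)cyclohexane-1-carboxylate (diketone) | CC(=O)CC[C@H]1[C@](C)(C(=O)OC)CCCC1=O | intermediate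
10 | methyl (1R,8aR)-1-methyl-6-oxo-1,2,3,4,6,7,8,8a-octahydronaphthalene-1-carboxylate (octalone) | O=C1CC[C@H]2[C@](C)(C(=O)OC)CCCC2=C1 | intermediate
11 | methyl (1R,4aR,8aR)-1,4a-dimethyl-6-[(trimethylsilyl)oxy]-1,2,3,4,4a,7,8,8a-octahydronaphthalene-1-carboxylate (cis-fused silyl enol ether) | C[Si](C)(C)OC=1CC[C@H]2[C@](C)(C(=O)OC)CCC[C@@]2(C)C=1 | intermediate
12 | methyl bromoacetate | COC(=O)CBr | starting material
13 | methyl (1R,4aR,5S,8aR)-5-(2-methoxy-2-oxoethyl)-1,4a-dimethyl-6-oxodecahydronaphthalene-1-carboxylate (same spatial arrangement at C4, C5, C9, C10 as in 25) | O=C1CC[C@H]2[C@](C)(C(=O)OC)CCC[C@@]2(C)[C@@H]1CC(=O)OC | intermediate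
14 | methylene diester: C8=C17 alkene, C19 methyl ester on C4, CH2CO2Me on C9 (4R,5R,9R,10S) | C=C1CC[C@H]2[C@](C)(C(=O)OC)CCC[C@@]2(C)[C@@H]1CC(=O)OC | intermediate
15 | diol: 19-hydroxy, 2-hydroxyethyl on C9 (4R,5R,9R,10S) | C=C1CC[C@H]2[C@](C)(CO)CCC[C@@]2(C)[C@@H]1CCO | intermediate
16 | iodo alcohol: 2-iodoethyl on C9, 19-hydroxy (4R,5R,9R,10S) | C=C1CC[C@H]2[C@](C)(CO)CCC[C@@]2(C)[C@@H]1CCI | intermediate
17 | tert-butyldimethyl(prop-2-yn-1-yloxy)silane | C#CCO[Si](C)(C)C(C)(C)C | starting material
18 | lithium acetylide of 17 | [Li]C#CCO[Si](C)(C)C(C)(C)C | intermediate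
19 | alkynyl alcohol: C9–CH2CH2–C≡C–CH2OTBS, 19-hydroxy (4R,5R,9R,10S) | C=C1CC[C@H]2[C@](C)(CO)CCC[C@@]2(C)[C@@H]1CCC#CCO[Si](C)(C)C(C)(C)C | intermediate
20 | acetate: 19-acetoxy, C15 OTBS (4R,5R,9R,10S) | C=C1CC[C@H]2[C@](C)(COC(C)=O)CCC[C@@]2(C)[C@@H]1CCC#CCO[Si](C)(C)C(C)(C)C | intermediate
21 | propargylic bromide: C9–CH2CH2–C≡C–CH2Br, 19-acetoxy (4R,5R,9R,10S) | C=C1CC[C@H]2[C@](C)(COC(C)=O)CCC[C@@]2(C)[C@@H]1CCC#CCBr | intermediate
22 | propargylzinc bromide from 21 (in equilibrium with its allenyl form) | C=C1CC[C@H]2[C@](C)(COC(C)=O)CCC[C@@]2(C)[C@@H]1CCC#CC[Zn]Br | intermediate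
23 | bromozinc 2-substituted buta-2,3-dienoate | C=C1CC[C@H]2[C@](C)(COC(C)=O)CCC[C@@]2(C)[C@@H]1CCC(=C=C)C(=O)O[Zn]Br | intermediate
24 | 2-substituted buta-2,3-dienoic acid (allenoic acid) | C=C1CC[C@H]2[C@](C)(COC(C)=O)CCC[C@@]2(C)[C@@H]1CCC(=C=C)C(=O)O | intermediate
25 | [(1R,4aS,5R,8aR)-1,4a-dimethyl-6-methylidene-5-[2-(2-oxo-2,5-dihydrofuran-3-yl)ethyl]decahydronaphthalen-1-yl]methyl acetate (labdane numbering 4R,5R,9R,10S) | C=C1CC[C@H]2[C@](C)(COC(C)=O)CCC[C@@]2(C)[C@@H]1CCC1=CCOC1=O | target

**Step count**
Total: 14 steps. Longest linear sequence: 14 steps (1 → 25, steps 1–14). Aldehyde 2 from step 1 is consumed in step 2, so every step lies on the one line; compounds 3, 12 and 17 are purchased and add no steps.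

**Steps most likely to fail**

Step 14 (proposed new method). What may go wrong: carboxylation of the propargyl/allenyl zinc may be slow or occur at C15 instead of C13, and reductive homocoupling of the bromide may compete. The fallback uses known chemistry only and sets out from 19, returning at 25. TBAF in THF would remove the silyl group to give enyne diol F1. NaAlH2(OCH2CH2OMe)2 in THF followed by I2 at −78 °C (alkoxide-directed trans-hydroalumination, then iodinolysis) would give (Z)-13-iodo diol F2, with iodine on C13 cis to the C15 carbinol. Carbonylative lactonisation (PdCl2(PPh3)2, CO 1 atm, Et3N, THF) would close the butenolide to give hydroxy butenolide F3. Ac2O/pyridine would then give 25.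

Step 4. What may go wrong: poor facial selectivity, because the dioxolane or ketone oxygen may compete with the ester for iridium. The fallback sets out from 7 and returns at 8, and changes the directing element to a strongly binding carboxylate. LiI in pyridine at reflux would cleave the methyl ester to give enone acid F4. Hydrogenation of its triethylammonium salt with [Rh(nbd)(dppb)]BF4 under H2 pressure, the carboxylate holding the metal on its own face, would give saturated keto acid F5 with H-5 cis to the carboxyl group. TMSCHN2 in MeOH/toluene would return ester 8.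

Step 7. What may go wrong: slow C-alkylation at the neopentyl enolate carbon, so that proton transfer scrambles the enolate and alkylation occurs at C7 or more than once. The fallback sets out from 11 and returns at 13, and avoids any free enolate by using an SN1-type electrophile. Silyl enol ether 11 with methyl chloro(phenylsulfanyl)acetate and ZnBr2 in CH2Cl2 (thionium-ion alkylation, again from the convex face) would give α-(phenylsulfanyl) keto diester F6. Bu3SnH/AIBN in toluene at 80 °C would remove the sulfur and give 13.

**Further compounds**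
F1 | step 14 | enyne diol (C9–CH2CH2–C≡C–CH2OH, 19-hydroxy) | C=C1CC[C@H]2[C@](C)(CO)CCC[C@@]2(C)[C@@H]1CCC#CCO
F2 | step 14 | (Z)-13-iodo diol (C9–CH2CH2–C(I)=CH–CH2OH, 19-hydroxy) | C=C1CC[C@H]2[C@](C)(CO)CCC[C@@]2(C)[C@@H]1CC/C(I)=C/CO
F3 | step 14 | hydroxy butenolide (19-deacetyl 25) | C=C1CC[C@H]2[C@](C)(CO)CCC[C@@]2(C)[C@@H]1CCC1=CCOC1=O
F4 | step 4 | enone acid (1R)-1-methyl-2-[2-(2-methyl-1,3-dioxolan-2-yl)ethylidene]-3-oxocyclohexane-1-carboxylic acid | CC1(C/C=C2/[C@](C)(C(=O)O)CCCC2=O)OCCO1
F5 | step 4 | saturated keto acid (1R,2S)-1-methyl-2-[2-(2-methyl-1,3-dioxolan-2-yl)ethyl]-3-oxocyclohexane-1-carboxylic acid | CC1(CC[C@H]2[C@](C)(C(=O)O)CCCC2=O)OCCO1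
F6 | step 7 | α-(phenylsulfanyl) keto diester (mixture at the sulfur-bearing carbon) | O=C1CC[C@H]2[C@](C)(C(=O)OC)CCC[C@@]2(C)[C@@H]1C(Sc1ccccc1)C(=O)OC
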